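**Retrosynthetic overview**
- The strategy rests on two features. The chain anisyl–Cβ–Cα(OH)–C9(=O) has the carbon skeleton of O-methyl-L-tyrosine with oxygen in place of nitrogen at Cα. The benzo ring of ring C has a methoxy group beside the carbon bearing C9, which is the pattern that O-addition then C-acylation of 3,5-dimethoxybenzyne delivers.
- Ring P is disconnected at O1–C8a (cyclodehydration) and C4a–C4 (Michael addition), with C2 set by catalyst-controlled ketone reduction. Ring F is disconnected at Cβ–O (oxidative benzylic closure onto one enol ether of a symmetric dimethoxydienone).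
- Ring C is disconnected at O–aryl and aryl–C9 (aryne insertion–acylation of a tertiary quinol onto a dioxolanone carbonyl). The Cα–C8 bond comes from the aldol of the tyrosine-derived dioxolanone enolate with 2,6-dimethoxybenzoquinone.
- Order of ring formation: dioxolanone (temporary) → ring C → ring F → ring P.

Key step: step 7

Labels: the dienone ring is numbered like a flavan A ring, C4a–C5(=O)–C6–C7–C8(spiro)–C8a; ring P is O1–C2(anisyl)–C3–C4–C4a–C8a; ring C is O–C8–Cα(OH)–C9(=O)–benzo ring; ring F is C8–Cα–Cβ(anisyl)–O–C7.

Assumption: the anisyl group on Cβ is taken to be more stable on the convex face of the cis-fused ring C/ring F system (cis to the Cα hydroxyl), as the target requires.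

**Route**

Step 1
Reactants: 1 O-methyl-L-tyrosine
Product: 2 (S)-2-hydroxy-3-(4-methoxyphenyl)propanoic acid
Conditions: NaNO2, 1 M H2SO4, 0 °C → rt
Reagents that add atoms: water, O
Why: Diazotization gives a diazonium ion that the neighbouring carboxylate displaces to an α-lactone, which water opens, so two inversions return the (S) configuration (diazotization–hydrolysis with anchimeric assistance).

Step 2
Reactants: 2 (S)-2-hydroxy-3-(4-methoxyphenyl)propanoic acid; 3 pivalaldehyde
Product: 4 (2S,5S)-2-tert-butyl-5-(4-methoxybenzyl)-1,3-dioxolan-4-one (cis)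
Conditions: TsOH·H2O (cat.), H2SO4 (cat.), pentane, reflux (Dean–Stark); recrystallization
Reagents that add atoms: none
Why: Acid-catalysed acetalization with azeotropic water removal is reversible and should favour the cis-dioxolanone, so the new acetal centre (S) is set by Cα under thermodynamic control and the minor trans isomer is removed by crystallization (first stage of self-regeneration of stereocentres).

Step 3
Reactants: 4 (2S,5S)-2-tert-butyl-5-(4-methoxybenzyl)-1,3-dioxolan-4-one; 5 2,6-dimethoxy-1,4-benzoquinone
Product: 7 (2S,5R)-2-tert-butyl-5-(1-hydroxy-2,6-dimethoxy-4-oxocyclohexa-2,5-dien-1-yl)-5-(4-methoxybenzyl)-1,3-dioxolan-4-one, via lithium enolate 6 (not isolated)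
Conditions: LiN(i-Pr)2, THF, −78 °C; 5 in THF/CH2Cl2, −78 °C; AcOH, −78 °C
Reagents that add atoms: none
Why: This is an aldol-type 1,2-addition of a lithium ester enolate to a quinone carbonyl (second stage of self-regeneration of stereocentres): the planar enolate 6 is shielded on one face by the tert-butyl group and attacks, anti to it, the ketone-like C1 carbonyl of 5 (the C4 carbonyl is a doubly vinylogous carbonate), so the former Cα–H is replaced by C8 with retention, and cold acetic acid protonates the aldolate before retro-aldol can set in.

Step 4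
Reactants: 8 3,5-dimethoxyphenol
Product: 9 2-bromo-3,5-dimethoxyphenol
Conditions: NBS, i-Pr2NH (cat.), CH2Cl2, −78 → 0 °C
Reagents that add atoms: N-bromosuccinimide, O=C1CCC(=O)N1Br
Why: Amine-mediated electrophilic aromatic bromination delivers bromine through a hydrogen-bonded N-bromoamine to the position ortho to the phenol OH, and C4 is additionally shielded by two flanking methoxy groups.

Step 5
Reactants: 9 2-bromo-3,5-dimethoxyphenol
Product: 10 (2-bromo-3,5-dimethoxyphenoxy)trimethylsilane
Conditions: (Me3Si)2NH, THF, 65 °C; concentrate
Reagents that add atoms: hexamethyldisilazane, C[Si](C)(C)N[Si](C)(C)C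
Why: O-Silylation of the phenol with hexamethyldisilazane loses only ammonia and should leave a crude silyl ether fit for the next step.

Step 6
Reactants: 10 (2-bromo-3,5-dimethoxyphenoxy)trimethylsilane
Product: 13 3,5-dimethoxy-2-(trimethylsilyl)phenyl trifluoromethanesulfonate, via aryllithium 11 (not isolated), via lithium silylphenoxide 12 (not isolated)
Conditions: n-BuLi, THF, −100 → −78 °C; Tf2O, −78 °C
Reagents that add atoms: triflic anhydride, O=S(=O)(OS(=O)(=O)C(F)(F)F)C(F)(F)F
Why: Bromine–lithium exchange gives aryllithium 11, a 1,3 O→C silyl shift (retro-Brook rearrangement) turns it into phenoxide 12, and triflation of that phenoxide gives the o-silylaryl triflate (standard route to fluoride-triggered aryne precursors).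

Step 7
Reactants: 7 (2S,5R)-2-tert-butyl-5-(1-hydroxy-2,6-dimethoxy-4-oxocyclohexa-2,5-dien-1-yl)-5-(4-methoxybenzyl)-1,3-dioxolan-4-one; 13 3,5-dimethoxy-2-(trimethylsilyl)phenyl trifluoromethanesulfonate
Product: 17 (3R)-3-hydroxy-2',5,6',7-tetramethoxy-3-(4-methoxybenzyl)spiro[chromane-2,1'-cyclohexa-2',5'-diene]-4,4'-dione, via 3,5-dimethoxybenzyne 14 (not isolated), via aryl cesium ether 15 (not isolated), via cesium hemiacetal alkoxide 16 (not isolated)
Conditions: CsF, 18-crown-6, THF, 0 °C → rt, 13 added slowly; pH 7 phosphate buffer
Reagents that add atoms: none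
Why: Proposed new method: fluoride desilylates 13 to aryne 14 and, acting as base, converts the tertiary quinol of 7 into its cesium alkoxide, which adds to the aryne carbon remote from methoxy and leaves aryl anion 15 ortho to methoxy; 15 attacks the dioxolanone carbonyl C9, the tetrahedral intermediate collapses to hemiacetal alkoxide 16, and 16 sheds pivalaldehyde and is protonated by the bifluoride formed at the start. The closest known reaction type is the aryne insertion–acylation of hydroxy esters (salicylates to xanthones), extended here to a tertiary alkoxide donor and an acylal-type lactone acceptor. Ring C closes by 6-exo-trig attack of the aryl carbanion on C9, following the intermolecular O-arylation. No stereocentre is created: Cα keeps the configuration fixed in step 3, and C8 is not stereogenic because its two dienone arms are identical. The step needs oxygen at the distal and carbon at the proximal aryne position, which the inductive distortion of the aryne by the flanking methoxy group secures, and it needs acylation of 15 to outrun protonation, which the aprotic medium and the activated carbonyl six atoms away should favour. The competing process is retro-aldol loss of the quinone from the alkoxide of 7, countered by generating the aryne slowly at low temperature so that the alkoxide is trapped as it forms.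

Step 8
Reactants: 17 (3R)-3-hydroxy-2',5,6',7-tetramethoxy-3-(4-methoxybenzyl)spiro[chromane-2,1'-cyclohexa-2',5'-diene]-4,4'-dione
Product: 18 ring F methoxy dienone: Cβ bonded to the oxygen on C7 in place of its methyl group, C8a still OMe; C8 (R), Cα (R), Cβ (S), anisyl cis to the Cα hydroxyl
Conditions: DDQ (1.3 equiv), 4 Å MS, ClCH2CH2Cl, 70 °C
Reagents that add atoms: none
Why: Proposed new method: DDQ should abstract hydride from the benzylic CH2 para to methoxy to give a p-methoxybenzylic cation that cannot eliminate because Cα is quaternary, the oxygen of the syn methoxy-enone arm then closes ring F (5-exo) and the oxonium ion passes its methyl group to the hydroquinone anion, the closest known reaction types being DDQ oxidative benzylic C–H cyclizations and dealkylative etherifications by methyl ethers; only the arm that gives a cis ring C/ring F junction can reach Cβ, so Cα fixes C8, and the anisyl group should take the convex face cis to the Cα hydroxyl, which sets Cβ.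

Step 9
Reactants: 18 ring F methoxy dienone
Product: 19 ring F vinylogous acid: 18 with C8a–OH in place of C8a–OMe (enol of the C8a/C5 1,3-dione); C8 (S) by priority change only, Cα (R), Cβ (S)
Conditions: LiCl, DMF, 90 °C; then 0.5 M HCl to pH 3, 0 °C
Reagents that add atoms: none
Why: Chloride should cleave the remaining methyl vinylogous ester by SN2 attack at the methyl carbon (Krapcho-type nucleophilic dealkylation), since the vinylogous carboxylate is a far better leaving group than the aryl ether oxygens and the secondary, neopentyl-like Cβ resists substitution.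

Step 10
Reactants: 19 ring F vinylogous acid; 20 3-chloro-1-(4-methoxyphenyl)propan-1-one
Product: 22 C4a-[3-(4-methoxyphenyl)-3-oxopropyl] derivative of 19, via 4-methoxyphenyl vinyl ketone 21 (not isolated)
Conditions: Et3N (2.2 equiv), THF, 0 °C → rt; aq. citric acid
Reagents that add atoms: none
Why: Triethylamine eliminates HCl from 20 to give enone 21, and the triethylammonium enolate of the vinylogous acid adds through its central carbon C4a (Michael addition of a cyclic 1,3-dione), C-alkylation being the thermodynamic outcome.

Step 11
Reactants: 22 C4a-[3-(4-methoxyphenyl)-3-oxopropyl] derivative of 19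
Product: 24 CNP0251458.1 (target), via (R)-benzylic alcohol 23 (not isolated)
Conditions: RuCl(p-cymene)[(R,R)-TsDPEN] (cat.), HCO2H–Et3N, DMF, 30 °C; then PPTS (cat.), 4 Å MS, CH2Cl2, rt
Reagents that add atoms: none
Why: Noyori-type asymmetric transfer hydrogenation should reduce only the unhindered anisyl ketone (C9 is a deactivated trioxygenated aryl ketone beside a quaternary carbon and the dione is masked as its enol), the (R,R) catalyst setting the (R) carbinol, and mild acid then condenses this hydroxyl with the ketone-like C8a carbonyl through the hemiketal and loss of water, which keeps the carbinol C–O bond and hence gives C2 (R).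

**Compound list**

1 | O-methyl-L-tyrosine | COc1ccc(C[C@H](N)C(=O)O)cc1 | starting material
2 | (S)-2-hydroxy-3-(4-methoxyphenyl)propanoic acid | COc1ccc(C[C@H](O)C(=O)O)cc1 | intermediate
3 | pivalaldehyde | CC(C)(C)C=O | starting material
4 | (2S,5S)-2-tert-butyl-5-(4-methoxybenzyl)-1,3-dioxolan-4-one | COc1ccc(C[C@@H]2O[C@H](C(C)(C)C)OC2=O)cc1 | intermediate
5 | 2,6-dimethoxy-1,4-benzoquinone | COC1=CC(=O)C=C(OC)C1=O | starting material
6 | lithium enolate of 4 | [Li+].[O-]C1=C(Cc2ccc(OC)cc2)O[C@H](C(C)(C)C)O1 | intermediate (not isolated)
7 | (2S,5R)-2-tert-butyl-5-(1-hydroxy-2,6-dimethoxy-4-oxocyclohexa-2,5-dien-1-yl)-5-(4-methoxybenzyl)-1,3-dioxolan-4-one | COC1=CC(=O)C=C(OC)C1(O)[C@@]2(Cc3ccc(OC)cc3)O[C@H](C(C)(C)C)OC2=O | intermediate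
8 | 3,5-dimethoxyphenol | COc1cc(O)cc(OC)c1 | starting material
9 | 2-bromo-3,5-dimethoxyphenol | COc1cc(O)c(Br)c(OC)c1 | intermediate
10 | (2-bromo-3,5-dimethoxyphenoxy)trimethylsilane | COc1cc(O[Si](C)(C)C)c(Br)c(OC)c1 | intermediate
11 | [2,4-dimethoxy-6-(trimethylsilyloxy)phenyl]lithium | [Li]c1c(O[Si](C)(C)C)cc(OC)cc1OC | intermediate (not isolated)
12 | lithium 3,5-dimethoxy-2-(trimethylsilyl)phenoxide | [Li+].[O-]c1cc(OC)cc(OC)c1[Si](C)(C)C | intermediate (not isolated)
13 | 3,5-dimethoxy-2-(trimethylsilyl)phenyl trifluoromethanesulfonate | COc1cc(OC)c([Si](C)(C)C)c(OS(=O)(=O)C(F)(F)F)c1 | intermediate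
14 | 3,5-dimethoxybenzyne | COC1=CC#CC(OC)=C1 | intermediate (not isolated)
15 | O-arylated quinol with aryl–cesium ortho to methoxy, dioxolanone intact | COC1=CC(=O)C=C(OC)C1(Oc1cc(OC)cc(OC)c1[Cs])[C@@]1(Cc2ccc(OC)cc2)O[C@H](C(C)(C)C)OC1=O | intermediate (not isolated)
16 | ring C closed, Cα–O–CH(t-Bu)–O⁻ cesium hemiacetal alkoxide | COC1=CC(=O)C=C(OC)C12Oc3cc(OC)cc(OC)c3C(=O)[C@]2(Cc2ccc(OC)cc2)O[C@@H]([O-])C(C)(C)C.[Cs+] | intermediate (not isolated)
17 | (3R)-3-hydroxy-2',5,6',7-tetramethoxy-3-(4-methoxybenzyl)spiro[chromane-2,1'-cyclohexa-2',5'-diene]-4,4'-dione | COC1=CC(=O)C=C(OC)C12Oc3cc(OC)cc(OC)c3C(=O)[C@@]2(O)Cc2ccc(OC)cc2 | intermediate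
18 | ring F methoxy dienone; C8 (R), Cα (R), Cβ (S) | C1=C(OC)[C@]23Oc4cc(OC)cc(OC)c4C(=O)[C@@]2(O)[C@H](c2ccc(OC)cc2)OC3=CC1=O | intermediate
19 | ring F vinylogous acid (C8a–OH); C8 (S), Cα (R), Cβ (S) | C1=C(O)[C@]23Oc4cc(OC)cc(OC)c4C(=O)[C@@]2(O)[C@H](c2ccc(OC)cc2)OC3=CC1=O | intermediate
20 | 3-chloro-1-(4-methoxyphenyl)propan-1-one | ClCCC(=O)c1ccc(OC)cc1 | starting material
21 | 1-(4-methoxyphenyl)prop-2-en-1-one | C=CC(=O)c1ccc(OC)cc1 | intermediate (not isolated)
22 | 19 bearing a 3-(4-methoxyphenyl)-3-oxopropyl group on C4a; C8 (S), Cα (R), Cβ (S) | O=C(CCC1=C(O)[C@]23Oc4cc(OC)cc(OC)c4C(=O)[C@@]2(O)[C@H](c2ccc(OC)cc2)OC3=CC1=O)c1ccc(OC)cc1 | intermediate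
23 | (R)-carbinol of 22 | O[C@H](CCC1=C(O)[C@]23Oc4cc(OC)cc(OC)c4C(=O)[C@@]2(O)[C@H](c2ccc(OC)cc2)OC3=CC1=O)c1ccc(OC)cc1 | intermediate (not isolated)
24 | CNP0251458.1; C2 (R), C8 (S), Cα (R), Cβ (S) | COc1ccc([C@H]2CCC3=C(O2)[C@]24Oc5cc(OC)cc(OC)c5C(=O)[C@@]2(O)[C@H](c2ccc(OC)cc2)OC4=CC3=O)cc1 | target

**Step count**

Total steps: 11. Longest linear sequence: 8 steps (1, 2, 3, 7, 8, 9, 10, 11 from O-methyl-L-tyrosine; the same length via 4, 5, 6 from 3,5-dimethoxyphenol).

**Steps most likely to fail**

Step 7. The cesium alkoxide of 7 may revert by retro-aldol cleavage to quinone and enolate before it meets the aryne. Alternatively, aryl anion 15 may be protonated to a simple aryl ether without closing ring C. The fallback sets out from 7 and returns at 17, replacing the aryne by an aryllithium acylation followed by nucleophilic aromatic substitution. 2-Bromo-1-fluoro-3,5-dimethoxybenzene F1 (from 1-fluoro-3,5-dimethoxybenzene and NBS in MeCN) is treated with n-BuLi at −78 °C to give (2-fluoro-4,6-dimethoxyphenyl)lithium F2. Compound 7 is first converted into its lithium alkoxide with LiN(SiMe3)2 at −78 °C and then treated with F2. Addition to the dioxolanone carbonyl, collapse with loss of pivalaldehyde and a cold acetic acid quench should give the fluoroaryl ketone F3 (the known acylation of organolithiums by such dioxolanones). Cs2CO3 in DMF at rt should then close ring C by intramolecular displacement of the fluoride ortho to the ketone by the tertiary alkoxide (the known chromanone closure by SNAr), giving 17.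

Step 8. Hydride abstraction from the benzylic CH2 may be too slow next to the electron-poor quaternary Cα. The benzylic cation may also be diverted into a 1,2-acyl (semipinacol) shift before the weakly nucleophilic methoxy oxygen captures it, or the new benzylic ether C–H may be oxidized further.

Step 11. The pendant hydroxyl may condense with the vinylogous-ester carbonyl C5 instead of C8a and give the linear dienone isomer. The acid may also ionize the p-methoxybenzylic alcohol and erode the catalyst-set configuration at C2. The fallback sets out from 19 and returns directly at 24, bypassing steps 10 and 11 by a domino Knoevenagel/hetero-Diels–Alder reaction. Paraformaldehyde and excess 4-methoxystyrene in dioxane at 80 °C should convert 19 into the C4a-methylene trione F4 (not isolated). Its ketone-like C8a carbonyl and the exocyclic methylene form the heterodiene, which adds the styrene with the anisyl carbon bonding to oxygen, closing ring P under neutral conditions with no free benzylic alcohol. In this variant C2 rests on substrate bias alone, so the C2 epimer would have to be removed by chromatography.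

**Further compounds**

F1 | step 7 | 2-bromo-1-fluoro-3,5-dimethoxybenzene | COc1cc(F)c(Br)c(OC)c1
F2 | step 7 | (2-fluoro-4,6-dimethoxyphenyl)lithium | COc1cc(F)c([Li])c(OC)c1
F3 | step 7 | (R)-2-hydroxy-1-(2-fluoro-4,6-dimethoxyphenyl)-2-(1-hydroxy-2,6-dimethoxy-4-oxocyclohexa-2,5-dien-1-yl)-3-(4-methoxyphenyl)propan-1-one | COC1=CC(=O)C=C(OC)C1(O)[C@](O)(Cc1ccc(OC)cc1)C(=O)c1c(F)cc(OC)cc1OC
F4 | step 11 | C4a-methylene trione from 19 and formaldehyde | C=C1C(=O)[C@]23Oc4cc(OC)cc(OC)c4C(=O)[C@@]2(O)[C@H](c2ccc(OC)cc2)OC3=CC1=O
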